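**Retrosynthetic overview**

1. Endgame: the hydroquinone is released from its dimethyl ether via the quinone. The chain ketone comes from a carbinol, made by joining aldehyde 11 to the (Z)-allylbarium 22 (bond between the carbinol carbon and its allylic CH2). Fragment 22 carries the arene and the Z-olefin (Still–Gennari olefination).
2. The enone comes from aldol condensation of a methyl ketone with aldehyde 6. The CH2CHO arm comes from anti-Markovnikov hydration of an ethynyl group.
3. Core 3 comes from one formal [3+2] cycloaddition of 1-acetyl-1-methylcyclopropane (1) with enyne 2. It forms ring bonds C1–C2 and C3–C4 and both quaternary stereocentres with the methyl groups cis.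
4. Enabling feature: ring carbon C1 is quaternary and carries the ketone carbonyl directly, next to ring CH2 C5. C1–C5–C4 plus that carbonyl is therefore a ring-opened 1-acylcyclopropane (enolate at C1, radical at C4), and C2(CH3)–C3H2 is a 1,1-disubstituted alkene whose third substituent (ethynyl, later CH2CHO) stabilises the radical.
5. Rings: the arene is bought; the cyclopentane is the only ring formed (step 1).

Key step: step 1

**Remarks**

- Ring locants: cyclopentane C1 bears the enone carbonyl, C2 bears the oxoalkenyl chain, and C3, C4, C5 are the CH2 groups going from C2 round to C1.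
- Which antipode of the salen ligand leads to (1R,2R)-3 cannot be derived with confidence. The one that delivers this configuration in a pilot run is to be taken.
- The carbinol centres of 8 and 23 should form as epimer mixtures and are erased in steps 5 and 15; their SMILES carry no descriptor there.
- Hydroxy ketone 23 may equilibrate with a six-membered hemiketal; the open form is the one oxidised in step 15.

**Route**

Step 1
Reactants: 1 1-(1-methylcyclopropyl)ethan-1-one; 2 2-methylbut-1-en-3-yne
Product: 3 1-[(1R,2R)-2-ethynyl-1,2-dimethylcyclopentyl]ethan-1-one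
Conditions: TiCl2(salen) (10 mol%, the antipode that gives (1R,2R)-3; salen = N,N'-bis(3,5-di-tert-butylsalicylidene)-trans-cyclohexane-1,2-diaminate), Mn powder (20 mol%), Et3N·HCl (20 mol%), 2 (4 equiv), EtOAc, 22 °C, sealed tube
Reagents that add atoms: none
Why: Proposed new method: after Mn has reduced the precatalyst, the trivalent titanium centre binds the carbonyl of 1 and transfers one electron, the ketyl opens the strained ring (its two CH2 groups are equivalent) to a tetravalent-titanium enolate at C1 with a primary radical at C4, this radical adds to the CH2 terminus of 2 to make the C3–C4 bond and a tertiary propargylic radical at C2, and that radical attacks the enolate carbon to make the C1–C2 bond, after which the titanium-bound ketyl hands the electron back to the metal and releases 3. The closest known reaction type is the radical redox-relay formal [3+2] cycloaddition of cyclopropyl ketones with alkenes (titanium–salen, SmI2 or photoredox catalysis), which has not been shown for an alkyl 1-methylcyclopropyl ketone with a 1,1-disubstituted enyne giving two adjacent quaternary carbons. The cyclopentane is the only ring closed and it closes in the 5-exo-trig mode. C1 is set by the chiral salen ligand, which leaves one face of the metal-bound enolate open, and C2 is set relative to C1 in the same transition state, where the bulky titanium enolate unit should lie syn to the slim ethynyl group and not to the methyl group, so that the two methyl groups end up cis. The step needs regioselective radical addition, cis selectivity and enantioselectivity: the first is secured by the conjugated alkyne of 2 (only attack at CH2 gives a stabilised tertiary radical, and the allenyl terminus cannot close a small ring), the second by the size difference between ethynyl and methyl, the third by the catalyst.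

Step 2
Reactants: 4 ethyl 2-hydroxy-2-methylpropanoate
Product: 5 ethyl 2-methyl-2-(triethylsilyloxy)propanoate
Conditions: Et3SiOTf, 2,6-lutidine, CH2Cl2, 0 °C
Reagents that add atoms: triethylsilyl trifluoromethanesulfonate, CC[Si](CC)(CC)OS(=O)(=O)C(F)(F)F
Why: Silyl ether formation; the silyl triflate is reactive enough for a tertiary alcohol.

Step 3
Reactants: 5 ethyl 2-methyl-2-(triethylsilyloxy)propanoate
Product: 6 2-methyl-2-(triethylsilyloxy)propanal
Conditions: iBu2AlH (1.1 equiv), CH2Cl2, −78 °C; then MeOH, aqueous potassium sodium tartrate (KNaC4H4O6)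
Reagents that add atoms: none
Why: Partial ester reduction; the α-silyloxy group stabilises the tetrahedral aluminium hemiacetal so that the aldehyde is released only on work-up.

Step 4
Reactants: 3 1-[(1R,2R)-2-ethynyl-1,2-dimethylcyclopentyl]ethan-1-one; 6 2-methyl-2-(triethylsilyloxy)propanal
Product: 8 1-[(1R,2R)-2-ethynyl-1,2-dimethylcyclopentyl]-3-hydroxy-4-methyl-4-(triethylsilyloxy)pentan-1-one (both C3 epimers), via lithium enolate 7 (not isolated)
Conditions: LiN(iPr)2 (1.05 equiv), THF, −78 °C; then 6, −78 °C; NH4Cl (aq)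
Reagents that add atoms: none
Why: Directed aldol addition; the methyl group is the only enolisable position of the ketone and is more acidic than the alkyne C–H, and 6 cannot enolise.

Step 5
Reactants: 8 1-[(1R,2R)-2-ethynyl-1,2-dimethylcyclopentyl]-3-hydroxy-4-methyl-4-(triethylsilyloxy)pentan-1-one
Product: 10 (E)-1-[(1R,2R)-2-ethynyl-1,2-dimethylcyclopentyl]-4-methyl-4-(triethylsilyloxy)pent-2-en-1-one, via mesylate 9 (not isolated)
Conditions: MsCl, Et3N, CH2Cl2, 0 °C; then DBU, 0 °C to rt
Reagents that add atoms: none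
Why: Mesylation followed by E1cB elimination, which should give the E-enone because the bulky quaternary carbon avoids the carbonyl.

Step 6
Reactants: 10 (E)-1-[(1R,2R)-2-ethynyl-1,2-dimethylcyclopentyl]-4-methyl-4-(triethylsilyloxy)pent-2-en-1-one
Product: 11 2-[(1R,2R)-1,2-dimethyl-2-{(E)-4-methyl-4-(triethylsilyloxy)pent-2-enoyl}cyclopentyl]acetaldehyde
Conditions: [CpRu(MeCN)3]PF6 (5 mol%), 5,5'-bis(trifluoromethyl)-2,2'-bipyridine (5 mol%), NMP/H2O 4:1, 25–50 °C
Reagents that add atoms: water, O
Why: Anti-Markovnikov hydration of a terminal alkyne through a ruthenium vinylidene, under neutral conditions that should leave the enone and the silyl ether untouched.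

Step 7
Reactants: 12 4-methoxy-2-methylphenol
Product: 13 2-bromo-4-methoxy-6-methylphenol
Conditions: N-bromosuccinimide, iPr2NH (10 mol%), CH2Cl2, 0 °C
Reagents that add atoms: N-bromosuccinimide, O=C1CCC(=O)N1Br
Why: Electrophilic aromatic bromination directed by the free phenol to its only open ortho position.

Step 8
Reactants: 13 2-bromo-4-methoxy-6-methylphenol
Product: 14 1-bromo-2,5-dimethoxy-3-methylbenzene
Conditions: MeI, K2CO3, acetone, reflux
Reagents that add atoms: iodomethane, CI
Why: Williamson ether synthesis on the phenoxide.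

Step 9
Reactants: 14 1-bromo-2,5-dimethoxy-3-methylbenzene
Product: 16 2-(2,5-dimethoxy-3-methylphenyl)ethan-1-ol, via aryllithium 15 (not isolated)
Conditions: t-BuLi (2.05 equiv), THF, −78 °C; then oxirane (3 equiv), −78 °C to rt; NH4Cl (aq)
Reagents that add atoms: oxirane, C1CO1
Why: Bromine–lithium exchange followed by SN2 ring opening of the epoxide by the aryllithium.

Step 10
Reactants: 16 2-(2,5-dimethoxy-3-methylphenyl)ethan-1-ol
Product: 17 2-(2,5-dimethoxy-3-methylphenyl)acetaldehyde
Conditions: Dess–Martin periodinane, NaHCO3, CH2Cl2, 0 °C; used crude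
Reagents that add atoms: none
Why: Dess–Martin oxidation, mild enough for an enolisable arylacetaldehyde.

Step 11
Reactants: 17 2-(2,5-dimethoxy-3-methylphenyl)acetaldehyde
Product: 18 ethyl (Z)-4-(2,5-dimethoxy-3-methylphenyl)-2-methylbut-2-enoate
Conditions: ethyl 2-[bis(2,2,2-trifluoroethoxy)phosphoryl]propanoate, KN(SiMe3)2, 18-crown-6, THF, −78 °C; then 17
Reagents that add atoms: ethyl 2-[bis(2,2,2-trifluoroethoxy)phosphoryl]propanoate, CCOC(=O)C(C)P(=O)(OCC(F)(F)F)OCC(F)(F)F
Why: Still–Gennari olefination; the electron-poor phosphonate under dissociating conditions eliminates fast from the kinetic adduct and should give the Z-trisubstituted enoate.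

Step 12
Reactants: 18 ethyl (Z)-4-(2,5-dimethoxy-3-methylphenyl)-2-methylbut-2-enoate
Product: 19 (Z)-4-(2,5-dimethoxy-3-methylphenyl)-2-methylbut-2-en-1-ol
Conditions: iBu2AlH (2.2 equiv), CH2Cl2, −78 °C; aqueous potassium sodium tartrate (KNaC4H4O6)
Reagents that add atoms: none
Why: 1,2-Reduction of the enoate to the allylic alcohol without touching the olefin geometry.

Step 13
Reactants: 19 (Z)-4-(2,5-dimethoxy-3-methylphenyl)-2-methylbut-2-en-1-ol
Product: 21 1-[(Z)-4-chloro-3-methylbut-2-en-1-yl]-2,5-dimethoxy-3-methylbenzene, via allylic mesylate 20 (not isolated)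
Conditions: MsCl, 2,4,6-collidine, LiCl, DMF, 0 °C
Reagents that add atoms: lithium chloride, [Li+].[Cl-]
Why: Mesylation and in situ SN2 displacement by chloride, which should proceed without allylic transposition or Z/E scrambling.

Step 14
Reactants: 21 1-[(Z)-4-chloro-3-methylbut-2-en-1-yl]-2,5-dimethoxy-3-methylbenzene; 11 2-[(1R,2R)-1,2-dimethyl-2-{(E)-4-methyl-4-(triethylsilyloxy)pent-2-enoyl}cyclopentyl]acetaldehyde
Product: 23 (E)-1-[(1R,2R)-2-{(Z)-6-(2,5-dimethoxy-3-methylphenyl)-2-hydroxy-4-methylhex-4-en-1-yl}-1,2-dimethylcyclopentyl]-4-methyl-4-(triethylsilyloxy)pent-2-en-1-one (both carbinol epimers), via allylbarium chloride 22 (not isolated)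
Conditions: activated barium (from BaI2 and lithium biphenylide, THF, rt), then 21, −78 °C; then 11, −78 °C; NH4Cl (aq)
Reagents that add atoms: none
Why: α-Selective carbonyl allylation with an allylbarium reagent, which at −78 °C should keep its Z geometry and add through the metal-bearing CH2 to the aldehyde, far more electrophilic than the hindered enone.

Step 15
Reactants: 23 (E)-1-[(1R,2R)-2-{(Z)-6-(2,5-dimethoxy-3-methylphenyl)-2-hydroxy-4-methylhex-4-en-1-yl}-1,2-dimethylcyclopentyl]-4-methyl-4-(triethylsilyloxy)pent-2-en-1-one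
Product: 24 (E)-1-[(1R,2R)-2-{(Z)-6-(2,5-dimethoxy-3-methylphenyl)-4-methyl-2-oxohex-4-en-1-yl}-1,2-dimethylcyclopentyl]-4-methyl-4-(triethylsilyloxy)pent-2-en-1-one
Conditions: Dess–Martin periodinane, NaHCO3, CH2Cl2, 0 °C to rt
Reagents that add atoms: none
Why: Dess–Martin oxidation under buffered, non-basic conditions, so that the β,γ-unsaturated ketone should not move into conjugation.

Step 16
Reactants: 24 (E)-1-[(1R,2R)-2-{(Z)-6-(2,5-dimethoxy-3-methylphenyl)-4-methyl-2-oxohex-4-en-1-yl}-1,2-dimethylcyclopentyl]-4-methyl-4-(triethylsilyloxy)pent-2-en-1-one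
Product: 25 (E)-1-[(1R,2R)-2-{(Z)-6-(2,5-dimethoxy-3-methylphenyl)-4-methyl-2-oxohex-4-en-1-yl}-1,2-dimethylcyclopentyl]-4-hydroxy-4-methylpent-2-en-1-one
Conditions: HF·pyridine, pyridine, THF, 0 °C to rt
Reagents that add atoms: none
Why: Fluoride-mediated silyl ether cleavage under buffered conditions that avoid enolate chemistry of the 1,5-diketone.

Step 17
Reactants: 25 (E)-1-[(1R,2R)-2-{(Z)-6-(2,5-dimethoxy-3-methylphenyl)-4-methyl-2-oxohex-4-en-1-yl}-1,2-dimethylcyclopentyl]-4-hydroxy-4-methylpent-2-en-1-one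
Product: 27 (E)-1-[(1R,2R)-2-{(Z)-6-(2,5-dihydroxy-3-methylphenyl)-4-methyl-2-oxohex-4-en-1-yl}-1,2-dimethylcyclopentyl]-4-hydroxy-4-methylpent-2-en-1-one, via quinone 26 (not isolated)
Conditions: (NH4)2Ce(NO3)6 (2.5 equiv), MeCN/H2O 2:1, 0 °C, 15 min; then Na2S2O4, H2O/Et2O, rt
Reagents that add atoms: water, O
Why: Oxidative demethylation of the hydroquinone dimethyl ether to the quinone (the ring oxygens come from water) followed by dithionite reduction, a neutral reduction that should spare the enone.

**Compound list**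

1 | 1-(1-methylcyclopropyl)ethan-1-one | CC(=O)C1(C)CC1 | starting material
2 | 2-methylbut-1-en-3-yne | C=C(C)C#C | starting material
3 | 1-[(1R,2R)-2-ethynyl-1,2-dimethylcyclopentyl]ethan-1-one | C#C[C@@]1(C)CCC[C@@]1(C)C(C)=O | intermediate
4 | ethyl 2-hydroxy-2-methylpropanoate | CCOC(=O)C(C)(C)O | starting material
5 | ethyl 2-methyl-2-(triethylsilyloxy)propanoate | CCOC(=O)C(C)(C)O[Si](CC)(CC)CC | intermediate
6 | 2-methyl-2-(triethylsilyloxy)propanal | O=CC(C)(C)O[Si](CC)(CC)CC | intermediate
7 | lithium enolate of 3 (lithium 1-[(1R,2R)-2-ethynyl-1,2-dimethylcyclopentyl]ethen-1-olate) | C#C[C@@]1(C)CCC[C@@]1(C)C(=C)O[Li] | intermediate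
8 | 1-[(1R,2R)-2-ethynyl-1,2-dimethylcyclopentyl]-3-hydroxy-4-methyl-4-(triethylsilyloxy)pentan-1-one (both C3 epimers) | C#C[C@@]1(C)CCC[C@@]1(C)C(=O)CC(O)C(C)(C)O[Si](CC)(CC)CC | intermediate
9 | 3-methanesulfonate of 8 | C#C[C@@]1(C)CCC[C@@]1(C)C(=O)CC(OS(C)(=O)=O)C(C)(C)O[Si](CC)(CC)CC | intermediate
10 | (E)-1-[(1R,2R)-2-ethynyl-1,2-dimethylcyclopentyl]-4-methyl-4-(triethylsilyloxy)pent-2-en-1-one | C#C[C@@]1(C)CCC[C@@]1(C)C(=O)/C=C/C(C)(C)O[Si](CC)(CC)CC | intermediate
11 | 2-[(1R,2R)-1,2-dimethyl-2-{(E)-4-methyl-4-(triethylsilyloxy)pent-2-enoyl}cyclopentyl]acetaldehyde | O=CC[C@@]1(C)CCC[C@@]1(C)C(=O)/C=C/C(C)(C)O[Si](CC)(CC)CC | intermediate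
12 | 4-methoxy-2-methylphenol | COc1ccc(O)c(C)c1 | starting material
13 | 2-bromo-4-methoxy-6-methylphenol | COc1cc(C)c(O)c(Br)c1 | intermediate
14 | 1-bromo-2,5-dimethoxy-3-methylbenzene | COc1cc(C)c(OC)c(Br)c1 | intermediate
15 | (2,5-dimethoxy-3-methylphenyl)lithium | COc1cc(C)c(OC)c([Li])c1 | intermediate
16 | 2-(2,5-dimethoxy-3-methylphenyl)ethan-1-ol | COc1cc(C)c(OC)c(CCO)c1 | intermediate
17 | 2-(2,5-dimethoxy-3-methylphenyl)acetaldehyde | COc1cc(C)c(OC)c(CC=O)c1 | intermediate
18 | ethyl (Z)-4-(2,5-dimethoxy-3-methylphenyl)-2-methylbut-2-enoate | CCOC(=O)/C(C)=C\Cc1cc(OC)cc(C)c1OC | intermediate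
19 | (Z)-4-(2,5-dimethoxy-3-methylphenyl)-2-methylbut-2-en-1-ol | OC/C(C)=C\Cc1cc(OC)cc(C)c1OC | intermediate
20 | (Z)-4-(2,5-dimethoxy-3-methylphenyl)-2-methylbut-2-en-1-yl methanesulfonate | CS(=O)(=O)OC/C(C)=C\Cc1cc(OC)cc(C)c1OC | intermediate
21 | 1-[(Z)-4-chloro-3-methylbut-2-en-1-yl]-2,5-dimethoxy-3-methylbenzene | ClC/C(C)=C\Cc1cc(OC)cc(C)c1OC | intermediate
22 | [(Z)-4-(2,5-dimethoxy-3-methylphenyl)-2-methylbut-2-en-1-yl]barium chloride | Cl[Ba]C/C(C)=C\Cc1cc(OC)cc(C)c1OC | intermediate
23 | (E)-1-[(1R,2R)-2-{(Z)-6-(2,5-dimethoxy-3-methylphenyl)-2-hydroxy-4-methylhex-4-en-1-yl}-1,2-dimethylcyclopentyl]-4-methyl-4-(triethylsilyloxy)pent-2-en-1-one (both carbinol epimers) | C/C(=C/Cc1cc(OC)cc(C)c1OC)CC(O)C[C@@]1(C)CCC[C@@]1(C)C(=O)/C=C/C(C)(C)O[Si](CC)(CC)CC | intermediate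
24 | (E)-1-[(1R,2R)-2-{(Z)-6-(2,5-dimethoxy-3-methylphenyl)-4-methyl-2-oxohex-4-en-1-yl}-1,2-dimethylcyclopentyl]-4-methyl-4-(triethylsilyloxy)pent-2-en-1-one | C/C(=C/Cc1cc(OC)cc(C)c1OC)CC(=O)C[C@@]1(C)CCC[C@@]1(C)C(=O)/C=C/C(C)(C)O[Si](CC)(CC)CC | intermediate
25 | (E)-1-[(1R,2R)-2-{(Z)-6-(2,5-dimethoxy-3-methylphenyl)-4-methyl-2-oxohex-4-en-1-yl}-1,2-dimethylcyclopentyl]-4-hydroxy-4-methylpent-2-en-1-one | C/C(=C/Cc1cc(OC)cc(C)c1OC)CC(=O)C[C@@]1(C)CCC[C@@]1(C)C(=O)/C=C/C(C)(C)O | intermediate
26 | 2-[(Z)-6-{(1R,2R)-2-[(E)-4-hydroxy-4-methylpent-2-enoyl]-1,2-dimethylcyclopentyl}-3-methyl-5-oxohex-2-en-1-yl]-6-methylcyclohexa-2,5-diene-1,4-dione | C/C(=C/CC1=CC(=O)C=C(C)C1=O)CC(=O)C[C@@]1(C)CCC[C@@]1(C)C(=O)/C=C/C(C)(C)O | intermediate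
27 | (E)-1-[(1R,2R)-2-{(Z)-6-(2,5-dihydroxy-3-methylphenyl)-4-methyl-2-oxohex-4-en-1-yl}-1,2-dimethylcyclopentyl]-4-hydroxy-4-methylpent-2-en-1-one | C/C(=C/Cc1cc(O)cc(C)c1O)CC(=O)C[C@@]1(C)CCC[C@@]1(C)C(=O)/C=C/C(C)(C)O | target

**Step count and risks**

Total step count: 17. Longest linear sequence: 11 steps (12 to 27 through steps 7–13 and 14–17).

Steps most likely to fail:

Step 1 (Proposed new method). Trivalent titanium may reduce a non-aryl ketone too slowly for ring opening. The tertiary propargylic radical may be reduced or may oligomerise before it closes on the enolate. The closure between two fully substituted carbons may show poor facial or cis/trans discrimination. The fallback uses known chemistry, a de Mayo sequence. It sets out from aldehyde 6 of the route together with two commercial compounds, 1,2-dimethylcyclopentene and 2,2,6-trimethyl-4H-1,3-dioxin-4-one (taken in place of 1 and 2), and comes back at compound 11. Irradiation (300 nm, MeCN/acetone, 0 °C) should give by [2+2] photocycloaddition the racemic cis-fused photoadduct F1. K2CO3 in MeOH should open the dioxanone with retro-aldol cleavage of the cyclobutane to the racemic keto ester F2, in which acetyl and CH2CO2Me are cis because the alkene adds suprafacially. Preparative chromatography on a chiral stationary phase should give the (1R,2R)-keto ester F3. LiN(iPr)2 at −78 °C should form the ketone enolate F4, which adds to 6 to give the aldol F5. MsCl/Et3N and then DBU should give, through the mesylate F6, the enone ester F7. iBu2AlH should reduce the ester and the enone carbonyl to the diol F8. Swern oxidation ((COCl)2, DMSO, CH2Cl2, −78 °C, then Et3N), which activates both hydroxyl groups before base is added and so avoids lactol formation, should give 11.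

Step 14. The allylbarium may undergo a 1,3-metal shift if it warms, with attack through the other allyl terminus or loss of Z geometry. Wurtz-type homocoupling may compete while it forms, and the reagent may also add to the enone. The fallback sets out from 21 and 11 and comes back at 24, so step 15 is not needed. Displacement with PhSO2Na in DMF should give the allylic sulfone F9. n-BuLi in THF at −78 °C should give the α-lithio sulfone F10, which adds through its sulfonyl-bearing carbon to 11 to give the β-hydroxy sulfone F11. Dess–Martin oxidation should give the β-keto sulfone F12. SmI2 in THF/MeOH at −78 °C should cleave the C–S bond and protonate the dienolate at the α-carbon to give 24.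

Step 6. Vinylidene formation at an alkyne flanked by two quaternary carbons may be slow, so that catalyst decay outruns hydration. The fallback sets out from 10 and comes back at 11. Hydroboration with dicyclohexylborane (1.1 equiv, THF, 0 °C), faster at a terminal alkyne than at the hindered enone, should give the (E)-alkenylborane F13. Oxidation with NaBO3·4H2O in THF/H2O at rt should give 11.

**Further compounds**

F1 | step 1 | racemic cis-fused [2+2] photoadduct of 1,2-dimethylcyclopentene and the dioxinone (cyclobutane fused to a 1,3-dioxan-4-one and to the cyclopentane; both enantiomers; syn or anti fusion at the dioxanone not specified) | CC1(C)OC(=O)C2[C@@]3(C)CCC[C@@]3(C)C2(C)O1.CC1(C)OC(=O)C2[C@]3(C)CCC[C@]3(C)C2(C)O1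
F2 | step 1 | racemic methyl 2-(cis-2-acetyl-1,2-dimethylcyclopentyl)acetate (both enantiomers) | COC(=O)C[C@@]1(C)CCC[C@@]1(C)C(C)=O.COC(=O)C[C@]1(C)CCC[C@]1(C)C(C)=O
F3 | step 1 | methyl 2-[(1R,2R)-2-acetyl-1,2-dimethylcyclopentyl]acetate | COC(=O)C[C@@]1(C)CCC[C@@]1(C)C(C)=O
F4 | step 1 | lithium enolate of F3 at the acetyl group | COC(=O)C[C@@]1(C)CCC[C@@]1(C)C(=C)O[Li]
F5 | step 1 | methyl 2-[(1R,2R)-2-{3-hydroxy-4-methyl-4-(triethylsilyloxy)pentanoyl}-1,2-dimethylcyclopentyl]acetate (both carbinol epimers) | COC(=O)C[C@@]1(C)CCC[C@@]1(C)C(=O)CC(O)C(C)(C)O[Si](CC)(CC)CC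
F6 | step 1 | methanesulfonate of F5 | COC(=O)C[C@@]1(C)CCC[C@@]1(C)C(=O)CC(OS(C)(=O)=O)C(C)(C)O[Si](CC)(CC)CC
F7 | step 1 | methyl 2-[(1R,2R)-1,2-dimethyl-2-{(E)-4-methyl-4-(triethylsilyloxy)pent-2-enoyl}cyclopentyl]acetate | COC(=O)C[C@@]1(C)CCC[C@@]1(C)C(=O)/C=C/C(C)(C)O[Si](CC)(CC)CC
F8 | step 1 | 2-[(1R,2R)-2-{(E)-1-hydroxy-4-methyl-4-(triethylsilyloxy)pent-2-en-1-yl}-1,2-dimethylcyclopentyl]ethan-1-ol (both carbinol epimers) | OCC[C@@]1(C)CCC[C@@]1(C)C(O)/C=C/C(C)(C)O[Si](CC)(CC)CC
F9 | step 14 | 1-[(Z)-4-(benzenesulfonyl)-3-methylbut-2-en-1-yl]-2,5-dimethoxy-3-methylbenzene | O=S(=O)(C/C(C)=C\Cc1cc(OC)cc(C)c1OC)c1ccccc1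
F10 | step 14 | α-lithio derivative of sulfone F9 | [Li]C(S(=O)(=O)c1ccccc1)/C(C)=C\Cc1cc(OC)cc(C)c1OC
F11 | step 14 | β-hydroxy sulfone from F10 and 11 (mixture of diastereomers at the two new centres) | OC(C[C@@]1(C)CCC[C@@]1(C)C(=O)/C=C/C(C)(C)O[Si](CC)(CC)CC)C(S(=O)(=O)c1ccccc1)/C(C)=C\Cc1cc(OC)cc(C)c1OC
F12 | step 14 | β-keto sulfone from oxidation of F11 (3-benzenesulfonyl derivative of 24) | O=C(C[C@@]1(C)CCC[C@@]1(C)C(=O)/C=C/C(C)(C)O[Si](CC)(CC)CC)C(S(=O)(=O)c1ccccc1)/C(C)=C\Cc1cc(OC)cc(C)c1OC
F13 | step 6 | (E)-alkenyl(dicyclohexyl)borane from hydroboration of the ethynyl group of 10 | C1CCCCC1B(C1CCCCC1)/C=C/[C@@]1(C)CCC[C@@]1(C)C(=O)/C=C/C(C)(C)O[Si](CC)(CC)CC
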